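**Retrosynthetic overview**

1. The target comes from a tris-silylated oxepine alcohol by oxidation of CH2OH to CO2H and removal of three aryl silyl ethers. The carboxyl carbon is carried as CH2OH because it is the tether of the key step.
2. Key disconnection (oxepine numbering O1, C2 quaternary, C3, C4, C5=C6, C7): the O1–C2 and C7–C6 bonds are made together by a formal (5+2) annulation of formaldehyde (O1–C7) onto the open chain C2–C6 of an (E)-γ-hydroxy enone that ends in a (Z)-vinylsilane.
3. Enabling feature: C2 is the β-carbon of the aryl enone and carries the hydroxymethyl group, so formaldehyde reaches it as a hemiformal (temporary 1,3-dioxolane ring, 5-exo oxa-Michael, catalyst-controlled stereocentre). C6 lies 1,5 to C2 and carries SiMe3 cis to the chain, so the oxocarbenium ion released from the dioxolane is captured at C6 (7-endo) with loss of silicon.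
4. The acyclic precursor is assembled by two stereoretentive Negishi couplings: a (Z)-β-iodoenone (from gentisic acid and a propargyl ether) with a homoallylic zinc reagent, itself made from an (E)-α-iodovinylsilane and the zinc reagent of the coumarate side chain (SeO2 oxidation of homoprenyl bromide).
5. Ring order: temporary dioxolane, then the oxepine, in one operation; no other ring is built.

Key step: step 12

The sense of induction in step 12 is not assigned in advance; a model run would show which pseudo-enantiomer of the thiourea catalyst gives the (R) centre.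

Abbreviations: TBS = tert-butyldimethylsilyl; PMB = 4-methoxybenzyl.

**Route**

Step 1
Reactants: 1 5-bromo-2-methylpent-2-ene
Product: 2 (2E)-5-bromo-2-methylpent-2-en-1-ol
Conditions: SeO2 (0.2 equiv), t-BuOOH (70% aq., 2.5 equiv), salicylic acid (0.1 equiv), CH2Cl2, rt
Reagents that add atoms: tert-butyl hydroperoxide CC(C)(C)OO
Why: Selenium dioxide allylic oxidation (Riley oxidation; ene reaction then [2,3]-sigmatropic shift) should hydroxylate the (E)-methyl group of the trisubstituted alkene selectively, which sets the (E) geometry of the side-chain alkene.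

Step 2
Reactants: 3 (2E)-3-(4-hydroxyphenyl)prop-2-enoic acid
Product: 5 (2E)-3-[4-(TBS-oxy)phenyl]prop-2-enoic acid, via silyl ester 4 (not isolated)
Conditions: TBSCl (2.3 equiv), imidazole (5 equiv), DMF, rt; then AcOH–THF–H2O (3:1:1), rt
Reagents that add atoms: tert-butyldimethylsilyl chloride CC(C)(C)[Si](C)(C)Cl
Why: Standard silylation of phenol and acid followed by selective hydrolysis of the labile silyl ester should leave the aryl silyl ether, which is stable to dilute acetic acid.

Step 3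
Reactants: 2 (2E)-5-bromo-2-methylpent-2-en-1-ol; 5 (2E)-3-[4-(TBS-oxy)phenyl]prop-2-enoic acid
Product: 6 (2E)-5-bromo-2-methylpent-2-en-1-yl (2E)-3-[4-(TBS-oxy)phenyl]prop-2-enoate
Conditions: DCC (1.1 equiv), DMAP (0.1 equiv), CH2Cl2, 0 °C→rt
Reagents that add atoms: none
Why: Steglich esterification of an unhindered primary allylic alcohol should proceed without touching either alkene geometry.

Step 4
Reactants: 7 (4-bromobut-1-yn-1-yl)trimethylsilane
Product: 9 [(1E)-4-bromo-1-iodobut-1-en-1-yl]trimethylsilane, via alkenylalane 8 (not isolated)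
Conditions: i-Bu2AlH (1.3 equiv), Et2O, rt→40 °C; then I2 (1.5 equiv), −78→0 °C
Reagents that add atoms: iodine II
Why: cis-Hydroalumination of a 1-silylalkyne in a donor solvent should place aluminium on the silicon-bearing carbon, and iodinolysis of the C–Al bond with retention should give the (E)-α-iodovinylsilane, in which silicon is cis to the bromoethyl chain.

Step 5
Reactants: 6 (2E)-5-bromo-2-methylpent-2-en-1-yl (2E)-3-[4-(TBS-oxy)phenyl]prop-2-enoate; 9 [(1E)-4-bromo-1-iodobut-1-en-1-yl]trimethylsilane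
Product: 11 (2E,6Z)-9-bromo-2-methyl-6-(trimethylsilyl)nona-2,6-dien-1-yl (2E)-3-[4-(TBS-oxy)phenyl]prop-2-enoate, via organozinc bromide 10 (not isolated)
Conditions: Zn dust (3 equiv, activated by BrCH2CH2Br and Me3SiCl), LiCl (1.5 equiv), THF, 50 °C; decant from Zn; then 9 (0.85 equiv), Pd(PPh3)4 (5 mol %), THF, rt
Reagents that add atoms: none
Why: LiCl-assisted zinc insertion into the primary bromide and Negishi sp3–sp2 coupling should take place only at the C(sp2)–I bond and with retention of geometry, so the (Z)-vinylsilane with silicon cis to the bromoethyl chain should result.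

Step 6
Reactants: 12 2,5-dihydroxybenzoic acid
Product: 13 TBS 2,5-bis(TBS-oxy)benzoate
Conditions: TBSCl (3.5 equiv), imidazole (7 equiv), DMF, rt→40 °C
Reagents that add atoms: tert-butyldimethylsilyl chloride CC(C)(C)[Si](C)(C)Cl
Why: Exhaustive silylation of both phenols and the acid is standard and should give the tris-silyl compound, which is used without chromatography.

Step 7
Reactants: 14 prop-2-yn-1-ol; 15 1-(chloromethyl)-4-methoxybenzene
Product: 16 1-methoxy-4-[(prop-2-yn-1-yloxy)methyl]benzene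
Conditions: NaH (1.1 equiv), n-Bu4NI (0.05 equiv), THF–DMF, 0 °C→rt
Reagents that add atoms: none
Why: Williamson ether synthesis of a primary alkoxide with a benzylic chloride should be straightforward.

Step 8
Reactants: 13 TBS 2,5-bis(TBS-oxy)benzoate; 16 1-methoxy-4-[(prop-2-yn-1-yloxy)methyl]benzene
Product: 18 1-[2,5-bis(TBS-oxy)phenyl]-4-(PMB-oxy)but-2-yn-1-one, via acid chloride 17 (not isolated)
Conditions: (COCl)2 (1.2 equiv), DMF (cat.), CH2Cl2, 0 °C→rt; evaporate; then 16 (1.1 equiv), PdCl2(PPh3)2 (2 mol %), CuI (4 mol %), Et3N (1.5 equiv), THF, rt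
Reagents that add atoms: none
Why: The silyl ester should be converted directly into the acid chloride under neutral Vilsmeier-type activation, and acyl Sonogashira coupling should then give the ynone without exposing the ortho-silyloxy aryl carbonyl to an alkoxide that could trigger silyl migration.

Step 9
Reactants: 18 1-[2,5-bis(TBS-oxy)phenyl]-4-(PMB-oxy)but-2-yn-1-one
Product: 19 (2Z)-1-[2,5-bis(TBS-oxy)phenyl]-3-iodo-4-(PMB-oxy)but-2-en-1-one
Conditions: NaI (2 equiv), AcOH, rt
Reagents that add atoms: sodium iodide [Na+].[I-]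
Why: Hydroiodination of the ynone by conjugate addition of iodide and anti protonation should give the kinetic (Z)-β-iodoenone, in which iodine is cis to the aroyl group.

Step 10
Reactants: 11 (2E,6Z)-9-bromo-2-methyl-6-(trimethylsilyl)nona-2,6-dien-1-yl (2E)-3-[4-(TBS-oxy)phenyl]prop-2-enoate; 19 (2Z)-1-[2,5-bis(TBS-oxy)phenyl]-3-iodo-4-(PMB-oxy)but-2-en-1-one
Product: 21 (2E,6Z,10E)-12-[2,5-bis(TBS-oxy)phenyl]-2-methyl-12-oxo-10-[(PMB-oxy)methyl]-6-(trimethylsilyl)dodeca-2,6,10-trien-1-yl (2E)-3-[4-(TBS-oxy)phenyl]prop-2-enoate, via organozinc bromide 20 (not isolated)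
Conditions: Zn dust (3 equiv, activated), LiCl (1.5 equiv), THF, 50 °C; decant from Zn; then 19 (0.85 equiv), Pd(PPh3)4 (5 mol %), THF, 0 °C→rt
Reagents that add atoms: none
Why: Negishi coupling of the β-iodoenone with retention should place the chain cis to the aroyl group and the CH2O-PMB group trans to it, the (E) geometry that later keeps the free alcohol from closing onto the ketone.

Step 11
Reactants: 21 the PMB ether described in step 10
Product: 22 (2E,6Z,10E)-12-[2,5-bis(TBS-oxy)phenyl]-10-(hydroxymethyl)-2-methyl-12-oxo-6-(trimethylsilyl)dodeca-2,6,10-trien-1-yl (2E)-3-[4-(TBS-oxy)phenyl]prop-2-enoate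
Conditions: DDQ (1.3 equiv), CH2Cl2–pH 7 phosphate buffer (10:1), 0 °C; product used at once
Reagents that add atoms: none
Why: Oxidative cleavage of the 4-methoxybenzyl ether under neutral conditions should leave silyl ethers, vinylsilane and enone geometry untouched.

Step 12
Reactants: 22 the (E)-γ-hydroxy enone described in step 11; 23 formaldehyde (charged as paraformaldehyde)
Product: 27 (2E)-5-[(2R)-2-{2-[2,5-bis(TBS-oxy)phenyl]-2-oxoethyl}-2-(hydroxymethyl)-2,3,4,7-tetrahydrooxepin-6-yl]-2-methylpent-2-en-1-yl (2E)-3-[4-(TBS-oxy)phenyl]prop-2-enoate, via hemiformal 24 (not isolated), via dioxolane 25 (not isolated), via trimethylsilyl ether 26 (not isolated)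
Conditions: (CH2O)n (1.2 equiv), 9-amino(9-deoxy)epi-quinine- or 9-amino(9-deoxy)epi-quinidine-derived 3,5-bis(trifluoromethyl)phenyl thiourea (10 mol %, the pseudo-enantiomer giving the (2R) product), CH2Cl2, rt; then Me3SiOTf (0.3 equiv), −78→0 °C; then 1 M aq. citric acid, THF, 0 °C
Reagents that add atoms: none
Why: Proposed new method: alcohol 22 and formaldehyde equilibrate to hemiformal 24, whose hydroxyl is deprotonated by the quinuclidine nitrogen of the bifunctional catalyst while its thiourea binds the aryl ketone, so that the alkoxide adds to the β-carbon of the enone in a 5-exo-trig oxa-Michael closure to dioxolane 25; the closest known reaction type is the amine–thiourea-catalysed hemiacetal/oxa-Michael synthesis of 1,3-dioxolanes from γ-hydroxy enones and aldehydes, extended here to formaldehyde and to a β,β-disubstituted enone. Me3SiOTf then silylates the less hindered primary acetal oxygen, the dioxolane opens to the oxocarbenium ion CH2=O+ on the tertiary oxygen, and the (Z)-vinylsilane attacks this ion through its silicon-bearing carbon in a 7-endo-trig closure (endocyclic to both π bonds), after which loss of Me3Si+ from the β-silyl cation restores the ring alkene and the silyl triflate; the closest known reaction type for this half is the Lewis-acid-promoted cyclisation of formaldehyde mixed acetals onto (Z)-vinylsilanes to give 2,3,4,7-tetrahydrooxepines. The single new stereocentre, the oxygen-bearing quaternary carbon, should be set in the oxa-Michael event by the chiral catalyst, which exposes one face of the hydrogen-bonded enone, and it should survive the second stage because no base is present and the temperature stays at or below 0 °C, so the β-alkoxy ketone should not eliminate. The step needs attack at the silicon-bearing carbon (seven-membered ring) and not at the neighbouring CH (six-membered ring), which the β-silicon effect and the cis relation of silicon and tether should secure, and it needs ionisation towards the tertiary oxygen, which should be secured because the silyl triflate binds the unhindered oxygen and only that ion can reach the vinylsilane through a seven-membered transition state. The enone is consumed in the first stage, so direct attack of the vinylsilane on the enone cannot compete once the Lewis acid is present.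

Step 13
Reactants: 27 the oxepine alcohol described in step 12
Product: 29 (2R)-2-{2-[2,5-bis(TBS-oxy)phenyl]-2-oxoethyl}-6-[(3E)-4-methyl-5-{[(2E)-3-(4-TBS-oxyphenyl)prop-2-enoyl]oxy}pent-3-en-1-yl]-2,3,4,7-tetrahydrooxepine-2-carboxylic acid, via aldehyde 28 (not isolated)
Conditions: TEMPO (0.2 equiv), PhI(OAc)2 (2.5 equiv), MeCN–H2O (1:1), rt
Reagents that add atoms: water O
Why: Oxoammonium (nitroxyl-catalysed) oxidation should take the primary alcohol to the aldehyde and, through its hydrate, to the acid; the quaternary α-carbon cannot epimerise and the weakly acidic medium should not open the β-alkoxy ketone.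

Step 14
Reactants: 29 the tris-silylated acid described in step 13
Product: 30 (2R)-2-[2-(2,5-dihydroxyphenyl)-2-oxoethyl]-6-[(3E)-5-{[(2E)-3-(4-hydroxyphenyl)prop-2-enoyl]oxy}-4-methylpent-3-en-1-yl]-2,3,4,7-tetrahydrooxepine-2-carboxylic acid
Conditions: HF·pyridine (excess), pyridine, THF, 0 °C→rt
Reagents that add atoms: none
Why: Fluoride cleavage of the three aryl silyl ethers under buffered, weakly acidic conditions should free the phenols while avoiding base-induced β-elimination of the ring oxygen, which would cost the stereocentre.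

**Compound list**

1 | 5-bromo-2-methylpent-2-ene | CC(C)=CCCBr | starting material
2 | (2E)-5-bromo-2-methylpent-2-en-1-ol | C/C(=C\CCBr)CO | intermediate
3 | (2E)-3-(4-hydroxyphenyl)prop-2-enoic acid (p-coumaric acid) | OC(=O)/C=C/c1ccc(O)cc1 | starting material
4 | TBS (2E)-3-[4-(TBS-oxy)phenyl]prop-2-enoate | CC(C)(C)[Si](C)(C)OC(=O)/C=C/c1ccc(O[Si](C)(C)C(C)(C)C)cc1 | intermediate
5 | (2E)-3-[4-(TBS-oxy)phenyl]prop-2-enoic acid | OC(=O)/C=C/c1ccc(O[Si](C)(C)C(C)(C)C)cc1 | intermediate
6 | (2E)-5-bromo-2-methylpent-2-en-1-yl (2E)-3-[4-(TBS-oxy)phenyl]prop-2-enoate | C/C(=C\CCBr)COC(=O)/C=C/c1ccc(O[Si](C)(C)C(C)(C)C)cc1 | intermediate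
7 | (4-bromobut-1-yn-1-yl)trimethylsilane | BrCCC#C[Si](C)(C)C | starting material
8 | [(1Z)-4-bromo-1-(trimethylsilyl)but-1-en-1-yl]bis(2-methylpropyl)alumane | BrCC/C=C(/[Al](CC(C)C)CC(C)C)[Si](C)(C)C | intermediate
9 | [(1E)-4-bromo-1-iodobut-1-en-1-yl]trimethylsilane | BrCC/C=C(/I)[Si](C)(C)C | intermediate
10 | organozinc bromide of 6: bromo[(3E)-4-methyl-5-{[(2E)-3-(4-TBS-oxyphenyl)prop-2-enoyl]oxy}pent-3-en-1-yl]zinc | C/C(=C\CC[Zn]Br)COC(=O)/C=C/c1ccc(O[Si](C)(C)C(C)(C)C)cc1 | intermediate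
11 | (2E,6Z)-9-bromo-2-methyl-6-(trimethylsilyl)nona-2,6-dien-1-yl (2E)-3-[4-(TBS-oxy)phenyl]prop-2-enoate | BrCC/C=C(/CC\C=C(/C)COC(=O)/C=C/c1ccc(O[Si](C)(C)C(C)(C)C)cc1)[Si](C)(C)C | intermediate
12 | 2,5-dihydroxybenzoic acid (gentisic acid) | OC(=O)c1cc(O)ccc1O | starting material
13 | TBS 2,5-bis(TBS-oxy)benzoate | CC(C)(C)[Si](C)(C)OC(=O)c1cc(O[Si](C)(C)C(C)(C)C)ccc1O[Si](C)(C)C(C)(C)C | intermediate
14 | prop-2-yn-1-ol | C#CCO | starting material
15 | 1-(chloromethyl)-4-methoxybenzene | COc1ccc(CCl)cc1 | starting material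
16 | 1-methoxy-4-[(prop-2-yn-1-yloxy)methyl]benzene | C#CCOCc1ccc(OC)cc1 | intermediate
17 | 2,5-bis(TBS-oxy)benzoyl chloride | O=C(Cl)c1cc(O[Si](C)(C)C(C)(C)C)ccc1O[Si](C)(C)C(C)(C)C | intermediate
18 | 1-[2,5-bis(TBS-oxy)phenyl]-4-(PMB-oxy)but-2-yn-1-one | O=C(C#CCOCc1ccc(OC)cc1)c1cc(O[Si](C)(C)C(C)(C)C)ccc1O[Si](C)(C)C(C)(C)C | intermediate
19 | (2Z)-1-[2,5-bis(TBS-oxy)phenyl]-3-iodo-4-(PMB-oxy)but-2-en-1-one | O=C(/C=C(\I)COCc1ccc(OC)cc1)c1cc(O[Si](C)(C)C(C)(C)C)ccc1O[Si](C)(C)C(C)(C)C | intermediate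
20 | organozinc bromide of 11: bromo[(3Z,7E)-8-methyl-9-{[(2E)-3-(4-TBS-oxyphenyl)prop-2-enoyl]oxy}-4-(trimethylsilyl)nona-3,7-dien-1-yl]zinc | Br[Zn]CC/C=C(/CC\C=C(/C)COC(=O)/C=C/c1ccc(O[Si](C)(C)C(C)(C)C)cc1)[Si](C)(C)C | intermediate
21 | (2E,6Z,10E)-12-[2,5-bis(TBS-oxy)phenyl]-2-methyl-12-oxo-10-[(PMB-oxy)methyl]-6-(trimethylsilyl)dodeca-2,6,10-trien-1-yl (2E)-3-[4-(TBS-oxy)phenyl]prop-2-enoate | O=C(/C=C(\CC/C=C(/CC\C=C(/C)COC(=O)/C=C/c1ccc(O[Si](C)(C)C(C)(C)C)cc1)[Si](C)(C)C)COCc1ccc(OC)cc1)c1cc(O[Si](C)(C)C(C)(C)C)ccc1O[Si](C)(C)C(C)(C)C | intermediate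
22 | (2E,6Z,10E)-12-[2,5-bis(TBS-oxy)phenyl]-10-(hydroxymethyl)-2-methyl-12-oxo-6-(trimethylsilyl)dodeca-2,6,10-trien-1-yl (2E)-3-[4-(TBS-oxy)phenyl]prop-2-enoate | O=C(/C=C(\CC/C=C(/CC\C=C(/C)COC(=O)/C=C/c1ccc(O[Si](C)(C)C(C)(C)C)cc1)[Si](C)(C)C)CO)c1cc(O[Si](C)(C)C(C)(C)C)ccc1O[Si](C)(C)C(C)(C)C | intermediate
23 | formaldehyde (from paraformaldehyde) | C=O | starting material
24 | hemiformal of 22: the 10-[(hydroxymethoxy)methyl] analogue | O=C(/C=C(\CC/C=C(/CC\C=C(/C)COC(=O)/C=C/c1ccc(O[Si](C)(C)C(C)(C)C)cc1)[Si](C)(C)C)COCO)c1cc(O[Si](C)(C)C(C)(C)C)ccc1O[Si](C)(C)C(C)(C)C | intermediate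
25 | (2E,6Z)-9-[(4R)-4-{2-[2,5-bis(TBS-oxy)phenyl]-2-oxoethyl}-1,3-dioxolan-4-yl]-2-methyl-6-(trimethylsilyl)nona-2,6-dien-1-yl (2E)-3-[4-(TBS-oxy)phenyl]prop-2-enoate | C[Si](C)(C)/C(CC\C=C(/C)COC(=O)/C=C/c1ccc(O[Si](C)(C)C(C)(C)C)cc1)=C\CC[C@@]1(CC(=O)c2cc(O[Si](C)(C)C(C)(C)C)ccc2O[Si](C)(C)C(C)(C)C)COCO1 | intermediate
26 | (2E)-5-[(2R)-2-{2-[2,5-bis(TBS-oxy)phenyl]-2-oxoethyl}-2-[(trimethylsilyloxy)methyl]-2,3,4,7-tetrahydrooxepin-6-yl]-2-methylpent-2-en-1-yl (2E)-3-[4-(TBS-oxy)phenyl]prop-2-enoate | C/C(=C\CCC1=CCC[C@@](CC(=O)c2cc(O[Si](C)(C)C(C)(C)C)ccc2O[Si](C)(C)C(C)(C)C)(CO[Si](C)(C)C)OC1)COC(=O)/C=C/c1ccc(O[Si](C)(C)C(C)(C)C)cc1 | intermediate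
27 | (2E)-5-[(2R)-2-{2-[2,5-bis(TBS-oxy)phenyl]-2-oxoethyl}-2-(hydroxymethyl)-2,3,4,7-tetrahydrooxepin-6-yl]-2-methylpent-2-en-1-yl (2E)-3-[4-(TBS-oxy)phenyl]prop-2-enoate | C/C(=C\CCC1=CCC[C@@](CC(=O)c2cc(O[Si](C)(C)C(C)(C)C)ccc2O[Si](C)(C)C(C)(C)C)(CO)OC1)COC(=O)/C=C/c1ccc(O[Si](C)(C)C(C)(C)C)cc1 | intermediate
28 | (2E)-5-[(2R)-2-{2-[2,5-bis(TBS-oxy)phenyl]-2-oxoethyl}-2-formyl-2,3,4,7-tetrahydrooxepin-6-yl]-2-methylpent-2-en-1-yl (2E)-3-[4-(TBS-oxy)phenyl]prop-2-enoate | C/C(=C\CCC1=CCC[C@@](CC(=O)c2cc(O[Si](C)(C)C(C)(C)C)ccc2O[Si](C)(C)C(C)(C)C)(C=O)OC1)COC(=O)/C=C/c1ccc(O[Si](C)(C)C(C)(C)C)cc1 | intermediate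
29 | (2R)-2-{2-[2,5-bis(TBS-oxy)phenyl]-2-oxoethyl}-6-[(3E)-4-methyl-5-{[(2E)-3-(4-TBS-oxyphenyl)prop-2-enoyl]oxy}pent-3-en-1-yl]-2,3,4,7-tetrahydrooxepine-2-carboxylic acid | C/C(=C\CCC1=CCC[C@@](CC(=O)c2cc(O[Si](C)(C)C(C)(C)C)ccc2O[Si](C)(C)C(C)(C)C)(C(=O)O)OC1)COC(=O)/C=C/c1ccc(O[Si](C)(C)C(C)(C)C)cc1 | intermediate
30 | (2R)-2-[2-(2,5-dihydroxyphenyl)-2-oxoethyl]-6-[(3E)-5-{[(2E)-3-(4-hydroxyphenyl)prop-2-enoyl]oxy}-4-methylpent-3-en-1-yl]-2,3,4,7-tetrahydrooxepine-2-carboxylic acid | C/C(=C\CCC1=CCC[C@@](CC(=O)c2cc(O)ccc2O)(C(=O)O)OC1)COC(=O)/C=C/c1ccc(O)cc1 | target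

**Totals and risks**

Total step count: 14. Longest linear sequence: 8 steps (steps 1, 3, 5, 10, 11, 12, 13, 14; the branch through steps 6, 8, 9 is equally long).

Steps most likely to fail:

Step 12 (proposed new method). The oxa-Michael event may show poor facial selectivity at the fully substituted β-carbon or may revert before the ring is opened, and the amine catalyst may interfere with the Lewis-acid stage. The fallback uses known chemistry and gives up catalyst control. From 22, the hemiformal addition would be run with an achiral base (DBU, paraformaldehyde, THF; base-mediated hemiacetal conjugate addition), and the racemic dioxolane F1 would be isolated. A separate acetal–vinylsilane cyclisation (Me3SiOTf, CH2Cl2, −78→0 °C) would give the racemic trimethylsilyl ether F2, which is hydrolysed on acidic work-up to the racemic oxepine alcohol F3. Preparative chromatography on a chiral stationary phase would separate the enantiomers; the (R) enantiomer is 27, where the route is rejoined.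

Step 5. Zerovalent palladium may insert into the allylic coumarate of the zinc reagent or of the product in competition with the hindered α-silyl vinyl iodide, and zinc insertion next to the ester may be slow; the same exposure recurs in step 10. The fallback changes the order of events so that no allylic ester meets palladium. From 2, silylation (TBSCl, imidazole, DMF) would give the silyl ether F4. Zinc insertion would give the organozinc bromide F5, which is coupled with 9 under Pd(PPh3)4 to the bromide F6. A second zinc insertion would give the organozinc bromide F7, which is coupled with 19 to the enone F8. Camphorsulfonic acid in MeOH at 0 °C would remove only the alkyl silyl ether to give the allylic alcohol F9, and Steglich esterification with 5 (DCC, DMAP) would give 21, where the route is rejoined.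

Step 13. The oxidation may stall at the hydrate of the hindered neopentyl aldehyde, or the iodine oxidant may attack the silylated hydroquinone ring. The fallback separates the two oxidation levels. From 27, Dess–Martin periodinane (NaHCO3, CH2Cl2) would give the aldehyde 28, now isolated, and a Pinnick oxidation (NaClO2, NaH2PO4, 2-methylbut-2-ene, t-BuOH–H2O) would give 29, where the route is rejoined.

**Further compounds**

F1 | step 12 | racemic 1,3-dioxolane (racemate of 25) | C[Si](C)(C)/C(CC\C=C(/C)COC(=O)/C=C/c1ccc(O[Si](C)(C)C(C)(C)C)cc1)=C\CCC1(CC(=O)c2cc(O[Si](C)(C)C(C)(C)C)ccc2O[Si](C)(C)C(C)(C)C)COCO1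
F2 | step 12 | racemic trimethylsilyl ether (racemate of 26) | C/C(=C\CCC1=CCCC(CC(=O)c2cc(O[Si](C)(C)C(C)(C)C)ccc2O[Si](C)(C)C(C)(C)C)(CO[Si](C)(C)C)OC1)COC(=O)/C=C/c1ccc(O[Si](C)(C)C(C)(C)C)cc1
F3 | step 12 | racemic oxepine alcohol (racemate of 27) | C/C(=C\CCC1=CCCC(CC(=O)c2cc(O[Si](C)(C)C(C)(C)C)ccc2O[Si](C)(C)C(C)(C)C)(CO)OC1)COC(=O)/C=C/c1ccc(O[Si](C)(C)C(C)(C)C)cc1
F4 | step 5 | {[(2E)-5-bromo-2-methylpent-2-en-1-yl]oxy}(tert-butyl)dimethylsilane | C/C(=C\CCBr)CO[Si](C)(C)C(C)(C)C
F5 | step 5 | bromo[(3E)-4-methyl-5-(TBS-oxy)pent-3-en-1-yl]zinc | C/C(=C\CC[Zn]Br)CO[Si](C)(C)C(C)(C)C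
F6 | step 5 | {[(2E,6Z)-9-bromo-2-methyl-6-(trimethylsilyl)nona-2,6-dien-1-yl]oxy}(tert-butyl)dimethylsilane | BrCC/C=C(/CC\C=C(/C)CO[Si](C)(C)C(C)(C)C)[Si](C)(C)C
F7 | step 5 | bromo[(3Z,7E)-8-methyl-9-(TBS-oxy)-4-(trimethylsilyl)nona-3,7-dien-1-yl]zinc | Br[Zn]CC/C=C(/CC\C=C(/C)CO[Si](C)(C)C(C)(C)C)[Si](C)(C)C
F8 | step 5 | (2E,6Z,10E)-1-[2,5-bis(TBS-oxy)phenyl]-11-methyl-3-[(PMB-oxy)methyl]-12-(TBS-oxy)-7-(trimethylsilyl)dodeca-2,6,10-trien-1-one | O=C(/C=C(\CC/C=C(/CC\C=C(/C)CO[Si](C)(C)C(C)(C)C)[Si](C)(C)C)COCc1ccc(OC)cc1)c1cc(O[Si](C)(C)C(C)(C)C)ccc1O[Si](C)(C)C(C)(C)C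
F9 | step 5 | (2E,6Z,10E)-1-[2,5-bis(TBS-oxy)phenyl]-12-hydroxy-11-methyl-3-[(PMB-oxy)methyl]-7-(trimethylsilyl)dodeca-2,6,10-trien-1-one | O=C(/C=C(\CC/C=C(/CC\C=C(/C)CO)[Si](C)(C)C)COCc1ccc(OC)cc1)c1cc(O[Si](C)(C)C(C)(C)C)ccc1O[Si](C)(C)C(C)(C)C
F0 | step 13 | none | none
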